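**Retrosynthetic overview**

1. The target is traced back to its 7-acetate; the last step is a neutral acetate cleavage.
2. Key disconnection: ring D is opened at its O–C(CH3)2 bond to a ring-B ortho-prenylphenol. Both prenyl groups are then traced back to O-allyl ethers: the C3′ prenyl to a 4′-O-(1,1-dimethylallyl) ether (Claisen), the C8 prenyl to a 5-O-prenyl ether (Claisen–Cope). One pot performs all three events.
3. Enabling features: the ring-D oxygen (O4′ of ring B) has a free ortho carbon (C3′), and its para carbon is blocked by C2. C8 of ring A is para to O5, which lies peri to the C4 carbonyl (chelation site for Eu). With O7 acetylated, C8 has no free hydroxyl neighbour, so only ring D can close.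
4. The bis-ether flavanone comes from 5-prenyloxy-7-acetoxychromone and an arylboronic acid by rhodium-catalysed asymmetric 1,4-addition, which sets C2 as (S).
5. Ring order: rings A and C come with commercial 5,7-dihydroxychromone (ring C is saturated and made stereogenic in the union), ring B comes from 4-bromophenol, and ring D is the only ring built and is closed last.

Key step: step 7

Assumption: 5,7-dihydroxychromone, 3-methylbut-2-en-1-ol, 4-bromophenol and 3-chloro-3-methylbut-1-yne are bought. The (S)-bisphosphine is assigned by analogy with the (S)-BINAP/cyclohexenone facial model; should the sense of induction be opposite, the (R)-ligand is used.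

**Route**

Step 1
Reactants: 1 5,7-dihydroxy-4H-chromen-4-one
Product: 2 5-hydroxy-4-oxo-4H-chromen-7-yl acetate
Conditions: Ac2O (1.05 equiv), pyridine, CH2Cl2, 0 °C
Reagents that add atoms: acetic anhydride, CC(=O)OC(C)=O
Why: Chemoselective O-acylation, because the 5-OH is locked in a hydrogen bond to the C4 carbonyl and only the free, more acidic 7-OH reacts with one equivalent of anhydride.

Step 2
Reactants: 2 5-hydroxy-4-oxo-4H-chromen-7-yl acetate; 3 3-methylbut-2-en-1-ol
Product: 4 5-[(3-methylbut-2-en-1-yl)oxy]-4-oxo-4H-chromen-7-yl acetate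
Conditions: PPh3, DIAD, THF, 0 → 25 °C
Reagents that add atoms: none
Why: Mitsunobu etherification, in which the chelated 5-OH serves as pronucleophile and attacks the primary carbon of the alkoxyphosphonium ion under neutral conditions that leave the aryl acetate intact.

Step 3
Reactants: 5 4-bromophenol; 6 3-chloro-3-methylbut-1-yne
Product: 7 1-bromo-4-[(2-methylbut-3-yn-2-yl)oxy]benzene
Conditions: CuCl2·2H2O (1 mol %), DBU, MeCN, 0 °C
Reagents that add atoms: none
Why: Copper-catalysed propargylic substitution through a copper allenylidene, the standard route to aryl 1,1-dimethylpropargyl ethers, which gives O-alkylation at the tertiary carbon.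

Step 4
Reactants: 7 1-bromo-4-[(2-methylbut-3-yn-2-yl)oxy]benzene
Product: 8 1-bromo-4-[(2-methylbut-3-en-2-yl)oxy]benzene
Conditions: H2 (1 atm), Pd/CaCO3 poisoned with Pb(OAc)2 (Lindlar catalyst), quinoline, EtOAc, 20 °C
Reagents that add atoms: none
Why: Lindlar semihydrogenation stops at the terminal alkene and spares the aryl bromide, and the ether is kept below 40 °C so that it does not rearrange early.

Step 5
Reactants: 8 1-bromo-4-[(2-methylbut-3-en-2-yl)oxy]benzene
Product: 11 {4-[(2-methylbut-3-en-2-yl)oxy]phenyl}boronic acid, via aryllithium 9 (not isolated), via lithium aryltriisopropoxyborate 10 (not isolated)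
Conditions: n-BuLi, THF, −78 °C; B(OiPr)3, −78 → 0 °C; 1 M HCl to pH 5, 0 °C
Reagents that add atoms: triisopropyl borate, CC(C)OB(OC(C)C)OC(C)C; water, O
Why: Bromine–lithium exchange, borate trapping and mild hydrolysis, which the ether survives because its O-bound carbon is quaternary (no Wittig rearrangement) and the work-up is only weakly acidic.

Step 6
Reactants: 4 5-[(3-methylbut-2-en-1-yl)oxy]-4-oxo-4H-chromen-7-yl acetate; 11 {4-[(2-methylbut-3-en-2-yl)oxy]phenyl}boronic acid
Product: 12 (2S)-2-{4-[(2-methylbut-3-en-2-yl)oxy]phenyl}-5-[(3-methylbut-2-en-1-yl)oxy]-4-oxochroman-7-yl acetate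
Conditions: [Rh(OH)(cod)]2 (2.5 mol %), (S)-MeO-F12-BIPHEP [(S)-2,2′-bis[bis(3,4,5-trifluorophenyl)phosphino]-6,6′-dimethoxy-1,1′-biphenyl] (5.5 mol %), toluene/H2O (10:1), 25–40 °C
Reagents that add atoms: none
Why: Rhodium-catalysed asymmetric 1,4-addition of an arylboronic acid to a chromone (Hayashi–Miyaura reaction), in which the aryl group on monovalent rhodium bound to the (S)-bisphosphine is expected to add to the Re face of C2 and so set the (2S) stereocentre, water protonates the rhodium enolate before ring C can open, the base-free medium keeps the acetate, and the hindered alkenes of both allyl ethers do not insert.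

Step 7
Reactants: 12 (2S)-2-{4-[(2-methylbut-3-en-2-yl)oxy]phenyl}-5-[(3-methylbut-2-en-1-yl)oxy]-4-oxochroman-7-yl acetate
Product: 16 (2S)-2-(2,2-dimethylchroman-6-yl)-5-hydroxy-8-(3-methylbut-2-en-1-yl)-4-oxochroman-7-yl acetate, via C6 dienone 13 (not isolated), via C8-prenyl aryl ether 14 (not isolated), via bis-prenyl diphenol 15 (not isolated)
Conditions: Eu(fod)3 (fod = 6,6,7,7,8,8,8-heptafluoro-2,2-dimethyloctane-3,5-dionate; 10 mol %), PhCl (0.02 M), 70 °C, then 120 °C; cool to 25 °C, Amberlyst 15 (dry sulfonic acid resin), 25–40 °C; filter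
Reagents that add atoms: none
Why: Eu(fod)3, chelated between the C4 carbonyl and O5 of ring A, triggers the [3,3] Claisen shift of the 5-O-prenyl ether to C6 (dienone 13) and the following [3,3] Cope shift to C8, the position para to O5, and enolization gives 14; at 120 °C the 1,1-dimethylallyl ether on ring B undergoes the aromatic Claisen rearrangement, which breaks the O–C(CH3)2 bond and delivers a normal prenyl group to the ortho carbon (the two ortho carbons are equivalent, the para carbon carries C2) to give 15. The sulfonic acid resin then protonates the ring-B alkene at its CH carbon, helped by the neighbouring phenolic OH, and the tertiary cation is captured by that oxygen, so that ring D closes in a 6-endo-trig Markovnikov hydroalkoxylation that re-forms the O–C(CH3)2 bond. The closest known reaction types are the Eu(fod)3-catalysed para-Claisen–Cope rearrangement of 5-O-prenylflavanone 7-acetates, the Claisen rearrangement of aryl 1,1-dimethylallyl ethers to ortho-prenylphenols and the acid-catalysed cyclization of ortho-prenylphenols to 2,2-dimethylchromans. No stereocentre is created; C2 takes part in no bond change and, without base, ring C cannot open by a retro-oxa-Michael reaction, so the (2S) configuration should be carried through. The step needs C8 over C6 regioselectivity, which rests on the Cope shift of 13 outrunning its enolization as is typical of the 7-acetate series, and it needs closure of ring D only: the C8 prenyl group is flanked by the ring oxygen O1 and the acetylated O7, and the free 5-OH is para to it and chelated, so a cation formed there has no oxygen to capture it and should revert by proton loss. The precursor 12 carries both C5 units only as O-allyl ethers, and this single one-pot operation makes the C8–C and C3′–C bonds and ring D without any reagent that adds atoms.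

Step 8
Reactants: 16 (2S)-2-(2,2-dimethylchroman-6-yl)-5-hydroxy-8-(3-methylbut-2-en-1-yl)-4-oxochroman-7-yl acetate
Product: 17 Euchrenone a16, (2S)-2-(2,2-dimethylchroman-6-yl)-5,7-dihydroxy-8-(3-methylbut-2-en-1-yl)chroman-4-one
Conditions: NH4OAc, MeOH/H2O (4:1), 25 °C
Reagents that add atoms: none
Why: Neutral NH4OAc-mediated hydrolysis of the activated aryl acetate avoids both acid, which would close the C8 prenyl group onto O7, and strong base, which would open ring C and racemize C2.

**Compound list**

1 | 5,7-dihydroxy-4H-chromen-4-one | O=c1ccoc2cc(O)cc(O)c12 | starting material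
2 | 5-hydroxy-4-oxo-4H-chromen-7-yl acetate | CC(=O)Oc1cc(O)c2c(c1)occc2=O | intermediate
3 | 3-methylbut-2-en-1-ol | CC(C)=CCO | starting material
4 | 5-[(3-methylbut-2-en-1-yl)oxy]-4-oxo-4H-chromen-7-yl acetate | CC(=O)Oc1cc(OCC=C(C)C)c2c(c1)occc2=O | intermediate
5 | 4-bromophenol | Oc1ccc(Br)cc1 | starting material
6 | 3-chloro-3-methylbut-1-yne | C#CC(C)(C)Cl | starting material
7 | 1-bromo-4-[(2-methylbut-3-yn-2-yl)oxy]benzene | C#CC(C)(C)Oc1ccc(Br)cc1 | intermediate
8 | 1-bromo-4-[(2-methylbut-3-en-2-yl)oxy]benzene | C=CC(C)(C)Oc1ccc(Br)cc1 | intermediate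
9 | {4-[(2-methylbut-3-en-2-yl)oxy]phenyl}lithium | [Li]c1ccc(OC(C)(C)C=C)cc1 | intermediate
10 | lithium triisopropoxy{4-[(2-methylbut-3-en-2-yl)oxy]phenyl}borate | [Li+].CC(C)O[B-](OC(C)C)(OC(C)C)c1ccc(OC(C)(C)C=C)cc1 | intermediate
11 | {4-[(2-methylbut-3-en-2-yl)oxy]phenyl}boronic acid | C=CC(C)(C)Oc1ccc(B(O)O)cc1 | intermediate
12 | (2S)-2-{4-[(2-methylbut-3-en-2-yl)oxy]phenyl}-5-[(3-methylbut-2-en-1-yl)oxy]-4-oxochroman-7-yl acetate | CC(=O)Oc1cc(OCC=C(C)C)c2c(c1)O[C@H](c1ccc(OC(C)(C)C=C)cc1)CC2=O | intermediate
13 | (2S)-6-(2-methylbut-3-en-2-yl)-2-{4-[(2-methylbut-3-en-2-yl)oxy]phenyl}-4,5-dioxo-3,4,5,6-tetrahydro-2H-chromen-7-yl acetate (C6 dienone, both C6 epimers) | C=CC(C)(C)C1C(=O)C2=C(C=C1OC(C)=O)O[C@H](c1ccc(OC(C)(C)C=C)cc1)CC2=O | intermediate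
14 | (2S)-5-hydroxy-2-{4-[(2-methylbut-3-en-2-yl)oxy]phenyl}-8-(3-methylbut-2-en-1-yl)-4-oxochroman-7-yl acetate | CC(C)=CCc1c(OC(C)=O)cc(O)c2c1O[C@H](c1ccc(OC(C)(C)C=C)cc1)CC2=O | intermediate
15 | (2S)-5-hydroxy-2-[4-hydroxy-3-(3-methylbut-2-en-1-yl)phenyl]-8-(3-methylbut-2-en-1-yl)-4-oxochroman-7-yl acetate | CC(C)=CCc1c(OC(C)=O)cc(O)c2c1O[C@H](c1ccc(O)c(CC=C(C)C)c1)CC2=O | intermediate
16 | (2S)-2-(2,2-dimethylchroman-6-yl)-5-hydroxy-8-(3-methylbut-2-en-1-yl)-4-oxochroman-7-yl acetate | CC(C)=CCc1c(OC(C)=O)cc(O)c2c1O[C@H](c1ccc3c(c1)CCC(C)(C)O3)CC2=O | intermediate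
17 | Euchrenone a16, (2S)-2-(2,2-dimethylchroman-6-yl)-5,7-dihydroxy-8-(3-methylbut-2-en-1-yl)chroman-4-one | CC(C)=CCc1c(O)cc(O)c2c1O[C@H](c1ccc3c(c1)CCC(C)(C)O3)CC2=O | target

**Summary**

Total step count: 8.
Longest linear sequence: 6 steps (5 → 7 → 8 → 11 → 12 → 16 → 17; steps 3, 4, 5, 6, 7, 8).

**Steps most likely to fail, with fallbacks**

Risk 1, step 7 (key step). During the acid stage the C8 prenyl group may be protonated often enough for double-bond migration, for acetyl loss from O7 followed by closure of a second chroman ring, or for acid-induced opening of ring C. In the first stage, part of dienone 13 may enolize instead of undergoing the Cope shift. The fallback closes ring D before the union, so that no acid ever meets a prenylated flavanone. It sets out from 8: heating in PhCl at 120 °C should give 4-bromo-2-(3-methylbut-2-en-1-yl)phenol F1 by Claisen rearrangement, and Amberlyst 15 should close it to 6-bromo-2,2-dimethylchroman F2 by the same O–C(CH3)2 bond formation. Bromine–lithium exchange with n-BuLi gives (2,2-dimethylchroman-6-yl)lithium F3, B(OiPr)3 gives lithium triisopropoxy(2,2-dimethylchroman-6-yl)borate F4, and mild acidic hydrolysis gives (2,2-dimethylchroman-6-yl)boronic acid F5. Rhodium-catalysed addition of F5 to 4 under the conditions of step 6 should give (2S)-2-(2,2-dimethylchroman-6-yl)-5-[(3-methylbut-2-en-1-yl)oxy]-4-oxochroman-7-yl acetate F6. Eu(fod)3 in CHCl3 at 60 °C should then convert F6, through its C6 dienone F7, into 16, where the route is rejoined.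

Risk 2, step 6. Facial discrimination on the 5-alkoxychromone may be poor, carbometalation may be slow because of the peri substituent, the rhodium enolate may open ring C (erosion of enantiomeric purity), or the 7-acetate may hydrolyse. The fallback is a racemic union followed by kinetic resolution. It sets out from 4 and 11: with [Rh(OH)(cod)]2 alone in toluene/H2O the racemic 2-{4-[(2-methylbut-3-en-2-yl)oxy]phenyl}-5-[(3-methylbut-2-en-1-yl)oxy]-4-oxochroman-7-yl acetate F8 should form. Asymmetric transfer hydrogenation (RhCl(Cp*)(TsDPEN) of the configuration that reduces the (2R)-ketone faster, HCO2H/Et3N, EtOAc, 25 °C), run to about half conversion, should turn the (2R)-enantiomer into (2R,4R)-4-hydroxy-2-{4-[(2-methylbut-3-en-2-yl)oxy]phenyl}-5-[(3-methylbut-2-en-1-yl)oxy]chroman-7-yl acetate F9 and leave the (2S)-ketone. Chromatographic separation returns the route to 12.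

Risk 3, step 2. Alkylation of the chelated, peri-hindered 5-OH may be sluggish, the phenol may be delivered in an SN2′ sense to give the tertiary ether, or PPh3 may add to the chromone enone. The fallback replaces Mitsunobu chemistry on the acetate by base-mediated alkylation under silyl protection, which is harmless because no stereocentre is present yet. It sets out from 1: TIPSCl/imidazole in DMF should give 5-hydroxy-7-[(triisopropylsilyl)oxy]-4H-chromen-4-one F10, and prenyl bromide with K2CO3 in acetone at 50 °C should give 5-[(3-methylbut-2-en-1-yl)oxy]-7-[(triisopropylsilyl)oxy]-4H-chromen-4-one F11. Bu4NF/AcOH in THF at 0 °C removes the silyl group to give 7-hydroxy-5-[(3-methylbut-2-en-1-yl)oxy]-4H-chromen-4-one F12, and Ac2O/pyridine returns the route to 4.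

**Further compounds**

F1 | step 7 | 4-bromo-2-(3-methylbut-2-en-1-yl)phenol | CC(C)=CCc1cc(Br)ccc1O
F2 | step 7 | 6-bromo-2,2-dimethylchroman | CC1(C)CCc2cc(Br)ccc2O1
F3 | step 7 | (2,2-dimethylchroman-6-yl)lithium | [Li]c1ccc2c(c1)CCC(C)(C)O2
F4 | step 7 | lithium triisopropoxy(2,2-dimethylchroman-6-yl)borate | [Li+].CC(C)O[B-](OC(C)C)(OC(C)C)c1ccc2c(c1)CCC(C)(C)O2
F5 | step 7 | (2,2-dimethylchroman-6-yl)boronic acid | OB(O)c1ccc2c(c1)CCC(C)(C)O2
F6 | step 7 | (2S)-2-(2,2-dimethylchroman-6-yl)-5-[(3-methylbut-2-en-1-yl)oxy]-4-oxochroman-7-yl acetate | CC(=O)Oc1cc(OCC=C(C)C)c2c(c1)O[C@H](c1ccc3c(c1)CCC(C)(C)O3)CC2=O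
F7 | step 7 | (2S)-2-(2,2-dimethylchroman-6-yl)-6-(2-methylbut-3-en-2-yl)-4,5-dioxo-3,4,5,6-tetrahydro-2H-chromen-7-yl acetate (C6 dienone, both C6 epimers) | C=CC(C)(C)C1C(=O)C2=C(C=C1OC(C)=O)O[C@H](c1ccc3c(c1)CCC(C)(C)O3)CC2=O
F8 | step 6 | racemic 2-{4-[(2-methylbut-3-en-2-yl)oxy]phenyl}-5-[(3-methylbut-2-en-1-yl)oxy]-4-oxochroman-7-yl acetate | CC(=O)Oc1cc(OCC=C(C)C)c2c(c1)OC(c1ccc(OC(C)(C)C=C)cc1)CC2=O
F9 | step 6 | (2R,4R)-4-hydroxy-2-{4-[(2-methylbut-3-en-2-yl)oxy]phenyl}-5-[(3-methylbut-2-en-1-yl)oxy]chroman-7-yl acetate | CC(=O)Oc1cc(OCC=C(C)C)c2c(c1)O[C@@H](c1ccc(OC(C)(C)C=C)cc1)C[C@H]2O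
F10 | step 2 | 5-hydroxy-7-[(triisopropylsilyl)oxy]-4H-chromen-4-one | CC(C)[Si](Oc1cc(O)c2c(c1)occc2=O)(C(C)C)C(C)C
F11 | step 2 | 5-[(3-methylbut-2-en-1-yl)oxy]-7-[(triisopropylsilyl)oxy]-4H-chromen-4-one | CC(C)=CCOc1cc(O[Si](C(C)C)(C(C)C)C(C)C)cc2occc(=O)c12
F12 | step 2 | 7-hydroxy-5-[(3-methylbut-2-en-1-yl)oxy]-4H-chromen-4-one | CC(C)=CCOc1cc(O)cc2occc(=O)c12
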